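The cyclohexene ring is disconnected at C2–C3 and C1–C6. Its alkene C4=C5 has an oxygen-bearing carbon on either side (C3 and C6), and the two remaining ring carbons, quaternary C1 with its one-carbon branch C7 and acetoxy-bearing C2, carry just what a 3-acetoxy-2-bromoacrolein would bring. A 1,4-dioxygenated butadiene therefore supplies C3–C6 and the enal supplies C1, C2 and C7. One catalyst-controlled Diels–Alder reaction should close the ring, form both bonds and set all four stereocentres, leaving bromide at C1 anti to the C6 oxygen for closure of the oxirane ring. The precursors are (1E,3E)-1-benzoyloxy-4-(triisopropylsilyloxy)butadiene and (Z)-3-acetoxy-2-bromoacrolein.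

Key step: step 5

Numbering: target numbering is used for all ring compounds. C1 is the quaternary epoxide carbon, C2 bears acetoxy, C3 bears benzoyloxy, C4=C5 is the alkene, C6 is the epoxide CH and C7 is the exocyclic carbon.

Assumption: the sense of induction is taken from the accepted binding model of α-bromo enals on this catalyst class (formyl C–H···O contact to the ring oxygen, s-trans enal, one aryl group covering the rear face), which calls for the (R)-catalyst; the (S)-catalyst would be used instead should the adduct prove to belong to the mirror-image series.

Step 1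
Reactants: 1 2-bromomalonaldehyde; 2 acetyl chloride
Product: 3 (Z)-3-acetoxy-2-bromoacrolein (acetoxy cis to bromine and trans to formyl)
Conditions: Et3N (1.0 equiv), CH2Cl2, −40 °C, then 2 (1.05 equiv), −40 to 0 °C; cold aqueous wash, used at once
Reagents that add atoms: none
Why: Irreversible O-acylation of the triethylammonium enolate of the strongly acidic 1,3-dialdehyde by the acyl chloride should give the vinylogous mixed anhydride, and the W-shaped enolate, in which each oxygen lies anti to the other formyl carbon, should deliver the enol acetate with acetoxy trans to formyl, which is the Z isomer.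

Step 2
Reactants: 4 (Z)-but-2-ene-1,4-diol; 5 benzoyl chloride
Product: 6 (Z)-4-hydroxybut-2-enyl benzoate
Conditions: 4 (3 equiv), 5 (1 equiv), pyridine, THF, 0 °C; surplus diol washed out with water
Reagents that add atoms: none
Why: Esterification with an acyl chloride under pyridine (Einhorn acylation) should stop at the monoester because the symmetrical diol is used in threefold excess.

Step 3
Reactants: 6 (Z)-4-hydroxybut-2-enyl benzoate
Product: 7 (Z)-4-oxobut-2-enyl benzoate
Conditions: activated MnO2 (15 equiv), CH2Cl2, 0 to 20 °C; filtered through Celite, concentrated cold and used at once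
Reagents that add atoms: none
Why: Oxidation of the primary allylic alcohol on the surface of activated MnO2 is neutral and should leave the cis alkene and the allylic benzoate untouched, whereas acidic chromium oxidants would isomerise the enal to the trans isomer.

Step 4
Reactants: 7 (Z)-4-oxobut-2-enyl benzoate
Product: 8 (1E,3E)-4-(triisopropylsilyloxy)buta-1,3-dienyl benzoate
Conditions: Et3N (1.6 equiv), Et2O, −78 °C, then i-Pr3SiOSO2CF3 (1.2 equiv), −78 to 0 °C; filtered through Et3N-deactivated silica
Reagents that add atoms: triisopropylsilyl trifluoromethanesulfonate, CC(C)[Si](C(C)C)(C(C)C)OS(=O)(=O)C(F)(F)F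
Why: Soft enolisation (silyl triflate with a tertiary amine) should O-silylate the enal and remove a γ-proton from the resulting 1-silyloxyallyl cation to give the silyl dienol ether, the s-trans enal leading to the E silyl enol ether, while the cis alkene of 7 holds the γ-carbon beside the formyl carbon so that allylic 1,3-strain turns the benzoyloxy group outward and the enol benzoate also forms E; any 1Z isomer arising from enal that has isomerised cannot reach the s-cis conformation and stays a spectator in step 5.

Step 5
Reactants: 8 (1E,3E)-4-(triisopropylsilyloxy)buta-1,3-dienyl benzoate; 3 (Z)-3-acetoxy-2-bromoacrolein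
Product: 9 (1S,2S,3R,6S)-2-acetoxy-3-(benzoyloxy)-1-bromo-6-(triisopropylsilyloxy)cyclohex-4-ene-1-carbaldehyde
Conditions: (3aR)-1-(2-methylphenyl)-3,3-diphenyltetrahydro-1H,3H-pyrrolo[1,2-c][1,3,2]oxazaborole (C24H24BNO, 20 mol %) protonated in situ with (CF3SO2)2NH (18 mol %), 3 (1.0 equiv), 8 (1.5 equiv), CH2Cl2, −78 °C; Et3N quench
Reagents that add atoms: none
Why: The formyl oxygen of 3 binds the boron of the N-protonated oxazaborolidine, which lowers the LUMO of the s-trans enal, and a concerted but asynchronous [4+2] cycloaddition follows in which diene carbon C3 (the terminus remote from the silyloxy donor and hence the nucleophilic one) bonds to the β-carbon C2 ahead of C6–C1 bonding; the closest known reaction type is the oxazaborolidinium-catalysed enantioselective Diels–Alder reaction of 2-bromoacrolein with 1-oxygenated butadienes. The cyclohexene ring is closed by intermolecular cycloaddition of the four-carbon diene onto the two-carbon dienophile, suprafacial on both partners, forming C2–C3 and C1–C6. Relative configuration follows from geometry: the (E,E)-diene puts the C3 and C6 oxygens cis, the (Z)-dienophile puts bromine at C1 and acetoxy at C2 cis, and formyl-endo approach (bromine and acetoxy exo) puts the formyl group cis and bromine trans to the C6 oxygen. Absolute configuration at C1, C2, C3 and C6 is set together by the catalyst, whose aryl group covers one face of the bound enal so that the diene adds to the Si face of C1 (Br > CHO > C2). The step needs regio-, endo- and face-selectivity: the first rests on the silyloxy group being a far stronger donor than the benzoyloxy group, the second on the formyl-endo preference that Lewis-acid-bound α-substituted enals show towards open-chain 1-oxygenated dienes, and the third on the catalyst. The bulky triisopropylsilyl group is chosen to resist silyl transfer to the acidic catalyst, which would otherwise start an achiral background reaction.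

Step 6
Reactants: 9 (1S,2S,3R,6S)-2-acetoxy-3-(benzoyloxy)-1-bromo-6-(triisopropylsilyloxy)cyclohex-4-ene-1-carbaldehyde
Product: 11 (1S,2S,3R,6S)-2-acetoxy-1-formyl-7-oxabicyclo[4.1.0]hept-4-en-3-yl benzoate, via tetrabutylammonium C6-alkoxide 10 (not isolated)
Conditions: Bu4NF (1.2 equiv), THF, 0 °C
Reagents that add atoms: none
Why: Fluoride-induced desilylation should free the C6 alkoxide, which lies anti to the C1–Br bond and displaces bromide in an intramolecular Williamson-type SN2 reaction (3-exo-tet, halohydrin-to-epoxide closure) with inversion at C1, so that the epoxide oxygen ends cis to the C3 benzoate and trans to the C2 acetate.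

Step 7
Reactants: 11 (1S,2S,3R,6S)-2-acetoxy-1-formyl-7-oxabicyclo[4.1.0]hept-4-en-3-yl benzoate
Product: 12 (1S,2S,3R,6S)-2-acetoxy-1-(hydroxymethyl)-7-oxabicyclo[4.1.0]hept-4-en-3-yl benzoate
Conditions: NaBH4 (0.5 equiv), MeOH/CH2Cl2 1:1, −78 °C; AcOH quench at −78 °C
Reagents that add atoms: none
Why: Chemoselective borohydride 1,2-reduction of the non-enolisable epoxy aldehyde should proceed at −78 °C, where the esters and the vinyl epoxide are inert and acyl migration to the new hydroxyl is slow; no stereocentre is formed.

Step 8
Reactants: 12 (1S,2S,3R,6S)-2-acetoxy-1-(hydroxymethyl)-7-oxabicyclo[4.1.0]hept-4-en-3-yl benzoate; 5 benzoyl chloride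
Product: 13 [(1S,2S,3R,6S)-2-acetoxy-3-(benzoyloxy)-7-oxabicyclo[4.1.0]hept-4-en-1-yl]methyl benzoate
Conditions: 5 (1.2 equiv), pyridine, 4-(dimethylamino)pyridine (5 mol %), CH2Cl2, 0 °C
Reagents that add atoms: none
Why: Nucleophile-catalysed acylation of the primary alcohol with an acyl chloride should give the benzoate under conditions too mild to open the epoxide or move the secondary esters.

Compound list
1 | 2-bromomalonaldehyde | O=CC(Br)C=O | starting material
2 | acetyl chloride | CC(=O)Cl | starting material
3 | (Z)-3-acetoxy-2-bromoacrolein | CC(=O)O/C=C(\Br)C=O | intermediate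
4 | (Z)-but-2-ene-1,4-diol | OC/C=C\CO | starting material
5 | benzoyl chloride | O=C(Cl)c1ccccc1 | starting material
6 | (Z)-4-hydroxybut-2-enyl benzoate | O=C(OC/C=C\CO)c1ccccc1 | intermediate
7 | (Z)-4-oxobut-2-enyl benzoate | O=C/C=C\COC(=O)c1ccccc1 | intermediate
8 | (1E,3E)-4-(triisopropylsilyloxy)buta-1,3-dienyl benzoate | O=C(O/C=C/C=C/O[Si](C(C)C)(C(C)C)C(C)C)c1ccccc1 | intermediate
9 | (1S,2S,3R,6S)-2-acetoxy-3-(benzoyloxy)-1-bromo-6-(triisopropylsilyloxy)cyclohex-4-ene-1-carbaldehyde | CC(=O)O[C@H]1[C@H](OC(=O)c2ccccc2)C=C[C@H](O[Si](C(C)C)(C(C)C)C(C)C)[C@]1(Br)C=O | intermediate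
10 | tetrabutylammonium C6-alkoxide of 9 (silyl group removed; all centres arranged as in 9) | CC(=O)O[C@H]1[C@H](OC(=O)c2ccccc2)C=C[C@H]([O-])[C@]1(Br)C=O.CCCC[N+](CCCC)(CCCC)CCCC | intermediate
11 | (1S,2S,3R,6S)-2-acetoxy-1-formyl-7-oxabicyclo[4.1.0]hept-4-en-3-yl benzoate | CC(=O)O[C@H]1[C@H](OC(=O)c2ccccc2)C=C[C@@H]2O[C@@]21C=O | intermediate
12 | (1S,2S,3R,6S)-2-acetoxy-1-(hydroxymethyl)-7-oxabicyclo[4.1.0]hept-4-en-3-yl benzoate | CC(=O)O[C@H]1[C@H](OC(=O)c2ccccc2)C=C[C@@H]2O[C@@]21CO | intermediate
13 | [(1S,2S,3R,6S)-2-acetoxy-3-(benzoyloxy)-7-oxabicyclo[4.1.0]hept-4-en-1-yl]methyl benzoate | CC(=O)O[C@H]1[C@H](OC(=O)c2ccccc2)C=C[C@@H]2O[C@@]21COC(=O)c1ccccc1 | target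

Total step count: 8. Longest linear sequence: 7 steps (4 → 6 → 7 → 8 → 9 → 11 → 12 → 13); step 1 is a one-step side branch.

The three steps most likely to fail, with one fallback each

The greatest risk lies in step 5. The catalyst may fail to discriminate the two faces of the enal once the β-acetoxy group alters the binding geometry, or silyl transfer from the diene to the acidic catalyst may open an achiral background cycloaddition, so that the ring forms with poor facial selectivity. The fallback for step 5 sets out from 8 and 3, takes the chirality from a resolution instead of a catalyst, and comes back to the route at 9. The two components are combined without catalyst in toluene at 20 to 40 °C. This thermal Diels–Alder reaction should favour the same regio- and endo-isomer but deliver it as the racemate, that is 9 together with its mirror image, the enantiomeric cycloadduct F1, after minor diastereomers are removed on silica. The enantiomers are then separated by preparative chromatography on a chiral stationary phase (cellulose tris(3,5-dimethylphenylcarbamate) coated on silica). The enantiomeric cycloadduct F1 is set aside and 9 is carried into step 6.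

The second risk lies in step 6. The freed C6 alkoxide sits β to the formyl group and may break the C1–C6 bond by retro-aldol fragmentation, or the basic fluoride may cause acyl migration or loss of hydrogen bromide across C1–C2, before bromide is displaced. The fallback for step 6 sets out from 9, removes the aldehyde before any alkoxide is generated, and comes back to the route at 13. NaBH4 (MeOH/CH2Cl2, −78 °C, AcOH quench) should reduce 9 to the bromo alcohol F2 without closing the primary bromohydrin. Benzoyl chloride 5 with pyridine and catalytic 4-(dimethylamino)pyridine should convert the bromo alcohol F2 into the bromo dibenzoate F3 in CH2Cl2 at 0 °C. HF·pyridine in THF should remove the silyl group of the bromo dibenzoate F3 under acidic conditions and give the bromohydrin F4 with the C6 hydroxyl trans to bromine. 1,8-Diazabicyclo[5.4.0]undec-7-ene in CH2Cl2 at 0 °C should then close the epoxide of the bromohydrin F4 by the same anti displacement, which gives 13 directly and makes steps 7 and 8 unnecessary.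

The third risk lies in step 4. The amine may isomerise the cis enal before it is silylated, or the neighbouring benzoate carbonyl may capture the O-silylated enal, so that the enol benzoate double bond forms with the wrong geometry or the diene does not form cleanly. The fallback for step 4 sets out from 4 and comes back to the route at 8. It exchanges the roles of the two oxygens, so that the carbon to be deprotonated carries the silyl ether and the benzoate is put on last by O-acylation of a metal dienolate. Diol 4 (3 equiv) with i-Pr3SiCl and imidazole in CH2Cl2 at 0 °C should give the monosilylated alcohol F5 after the surplus diol is washed out. Activated MnO2 in CH2Cl2 should oxidise the monosilylated alcohol F5 to the cis silyloxy enal F6 without touching the alkene geometry. t-BuOK in THF at −78 °C should remove a γ-proton of the cis silyloxy enal F6 and give the potassium dienolate F7. Allylic 1,3-strain across the cis alkene turns the silyloxy group outward, and the extended enolate places the oxygen trans, so both double bonds should form E. Benzoyl chloride 5 added at −78 °C should acylate the potassium dienolate F7 on oxygen and give 8.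

Further compounds
F1 | step 5 | ent-9, (1R,2R,3S,6R)-2-acetoxy-3-(benzoyloxy)-1-bromo-6-(triisopropylsilyloxy)cyclohex-4-ene-1-carbaldehyde | CC(=O)O[C@@H]1[C@@H](OC(=O)c2ccccc2)C=C[C@@H](O[Si](C(C)C)(C(C)C)C(C)C)[C@@]1(Br)C=O
F2 | step 6 | bromo alcohol: 9 with the formyl group reduced to hydroxymethyl, all centres arranged as in 9 | CC(=O)O[C@H]1[C@H](OC(=O)c2ccccc2)C=C[C@H](O[Si](C(C)C)(C(C)C)C(C)C)[C@]1(Br)CO
F3 | step 6 | bromo dibenzoate: F2 with the primary hydroxyl benzoylated | CC(=O)O[C@H]1[C@H](OC(=O)c2ccccc2)C=C[C@H](O[Si](C(C)C)(C(C)C)C(C)C)[C@]1(Br)COC(=O)c1ccccc1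
F4 | step 6 | bromohydrin: F3 with the C6 silyl ether cleaved to the free hydroxyl, trans to bromine | CC(=O)O[C@H]1[C@H](OC(=O)c2ccccc2)C=C[C@H](O)[C@]1(Br)COC(=O)c1ccccc1
F5 | step 4 | (Z)-4-(triisopropylsilyloxy)but-2-en-1-ol | OC/C=C\CO[Si](C(C)C)(C(C)C)C(C)C
F6 | step 4 | (Z)-4-(triisopropylsilyloxy)but-2-enal | O=C/C=C\CO[Si](C(C)C)(C(C)C)C(C)C
F7 | step 4 | potassium (1E,3E)-4-(triisopropylsilyloxy)buta-1,3-dien-1-olate | [K+].[O-]/C=C/C=C/O[Si](C(C)C)(C(C)C)C(C)C
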